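Pestalone G: route by [4+2] construction of ring B on a ring A side chain

## The problem

Numbering used throughout:
- Ring A is C1'–C6': C1' ketone, C2' OMe, C3' Cl, C4' Me, C5' Br, C6' OH.
- Ring B is C1–C6: C1 ketone, C2 CHO, C3 OH, C4 H, C5 OH, C6 prenyl.

One carbonyl carbon joins a hexasubstituted and a pentasubstituted benzene ring. All four ortho positions are occupied, so any bond made between that carbon and a finished arene forms at a very crowded centre.

In ring A, chlorine and bromine differ only in their relation to the oxygens. C3' is para to OH and ortho to OMe. C5' is ortho to OH and para to OMe. Both halogens must go in before ring B and the prenyl group exist, because a resorcinol ring and a trisubstituted alkene react faster with X+ than ring A does. Once C5'–Br is in place, alkyllithium and aryllithium reagents and most Pd(0) chemistry are unsafe.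

In ring B, the ketone sits on C1, meta to both hydroxyl groups. It cannot be brought in by electrophilic substitution, and five contiguous substituents would otherwise have to be placed one at a time.

Two groupings are fragile, so the end of the route must be close to neutral:
- The prenyl group next to C5–OH closes to a chroman in strong acid.
- The o-formyl ketone isomerises to a phthalide with base (Cannizzaro–Tishchenko type) and condenses with amines.

There is no stereocentre to set.

The feature that opens the key step is the following. C3(OH)–C4(H)–C5(OH)–C6(CH2CH=CMe2) is, carbon for carbon, the C1–C4 chain of a γ-prenylated acetoacetate. C1 and C2 carry two carbonyl groups in a 1,4-relation, as the alkene carbons of an ene-dicarbonyl compound do. Ring B is therefore a [4+2] adduct that has lost HX and MeOH.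

## Retrosynthesis

**18 ⇒ 17 ⇒ 16 ⇒ 10 + 15.** The bonds cut are C1–C6 and C2–C3 of ring B.
- Cutting either aryl–CO bond instead leaves ring B as a pentasubstituted arene to be made separately, and it forces a union between two di-ortho-substituted partners.
- The other [4+2] partitions of ring B put oxygen on the dienophile or pair two termini of like polarity.
- The chosen partition gives a 1,3-dioxygenated diene 15. Its nucleophilic end is the future C6, and it meets the future C1.
- The precursors are much simpler than the product. Compound 10 has one ring and a four-carbon chain, and 15 is acyclic.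
- The forward step must give one orientation, must add to C=C and not to C=O, and must aromatise by loss of HBr and MeOH. Desilylation of 17 then gives 18.

**10 ⇒ 9 ⇒ 8.** The bonds cut are the vinylic C–Br bond and the aldehyde C=O (back to its acetal).
- The corresponding alkyne (F1, kept as the fallback) has two acceptors of nearly equal strength and no element that fixes the orientation.
- A bromine on the formyl-bearing carbon marks that carbon as the partner of the ketene-acetal carbon, as a halogen does in haloquinones. It also keeps the alkyne oxidation level.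
- The forward reaction places it without ambiguity. While the aldehyde is still an acetal, the ketone of 8 is the only acceptor, so bromide adds β to it, on the acetal-bearing carbon.

**8 ⇒ 7 ⇒ 6 ⇒ 4 + 5.** The bond cut is the one between the ketone carbon and the alkyne carbon.
- The crowded carbonyl carbon of ring A is approached by the slimmest carbon nucleophile, an acetylide, and not by an arene.
- The TBS group of 8 masks C6'–OH, which would otherwise add to the ynone. It was chosen because it leaves together with the TMS groups in the last operation.
- The forward steps are an acetylide addition, an oxidation and a silylation.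

**4 ⇒ 3 ⇒ 2 ⇒ 1.** The bonds cut are C1'–CHO, C5'–Br and C3'–Cl.
- Each substitution leaves fewer open positions for the next. Chlorine goes para to OH, bromine para to OMe, and the formyl group takes the last free carbon.
- Chlorine comes before bromine because Cl+ can displace bromine by ipso attack, whereas Br+ does not displace chlorine.
- Only the first substitution has to choose between two activated sites.

**15 ⇒ 14 ⇒ 13 ⇒ 11 + 12.** The bond cut is the one between the future C6 and the prenyl CH2.
- The prenyl group is attached to an sp3 carbon by dianion alkylation, so the positional problems of aromatic prenylation never arise.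
- Two O-silylations then turn 13 into the diene.

## Roads not taken

**Alternative 1:** This is the most obvious cut, ketone carbon–C1 (ring B).
- Forward step: Br/Li exchange on the protected ring B bromide A1, addition to the MOM-protected ring A aldehyde A2 to give the benzhydrol A3, then oxidation and three deprotections.
- A1 needs bromine, masked formyl, prenyl and two protecting groups placed one after another on an arene.
- The union joins two di-ortho-substituted partners.
- For this target in particular, C5'–Br of A2 sits on an electron-poor polyhaloarene, so it is a ready exchange partner for the aryllithium. The bromine would be scrambled, or it would have to be introduced later, when ring B and the prenyl group outcompete ring A for Br+.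
- The chosen plan needs no aryl–metal species after bromination and no separate oxidation after the union.

**Alternative 2:** The cut is ketone carbon–C1' (ring A).
- Forward step: I/Mg exchange in the aryl ester A4, made from the protected ring B acid A5, followed by a 1,3 O→C acyl shift (anionic Fries rearrangement).
- The polarity is natural and C6'–OH is set free.
- A5 is, however, as laborious as A1.
- The formyl group must stay masked, because an aryl 2-formylbenzoate collapses to a phthalide as soon as a nucleophile touches the aldehyde.
- The shift runs through a four-membered transition state onto a carbonyl group flanked on both sides.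
- The chosen plan builds ring B and the ketone environment in one step, with one protecting group.

**Alternative 3:** Both aryl–CO bonds are cut.
- Forward step: a three-component carbonylative Suzuki coupling of the iodide A6, CO and the boronate A7.
- A tetra-ortho-substituted ketone asks a hindered aroyl–palladium species to transmetalate with a hindered boronate. Decarbonylation and direct biaryl coupling compete.
- C5'–Br is a second site for oxidative addition.
- A7 again presupposes a finished ring B.

Key step: step 12

Assumption: the SMILES holds no stereocentre and no stereogenic double bond, and rotation about the aryl–CO bonds is taken as fast. The compound is therefore achiral, and the constitution alone defines the target.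

## Route

Step 1
Reactants: 1 3-methoxy-5-methylphenol
Product: 2 4-chloro-3-methoxy-5-methylphenol
Conditions: SO2Cl2 (1.0 equiv), i-Pr2O (4 equiv), CH2Cl2, −10 °C to rt
Reagents that add atoms: sulfuryl chloride ClS(Cl)(=O)=O
Why: Electrophilic aromatic chlorination; C4 is para to the stronger donor OH and ortho to OMe, and the ether additive hydrogen-bonds to OH, which strengthens its para direction and shields both ortho positions, the same bias that turns 3,5-dimethylphenol into its 4-chloro derivative.

Step 2
Reactants: 2 4-chloro-3-methoxy-5-methylphenol
Product: 3 2-bromo-4-chloro-5-methoxy-3-methylphenol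
Conditions: NBS (1.0 equiv), MeCN, −10 °C to 0 °C, dark
Reagents that add atoms: N-bromosuccinimide O=C1CCC(=O)N1Br
Why: Electrophilic aromatic bromination; of the two open positions, the one ortho to OH and para to OMe is attacked in preference to the one wedged between the two oxygens, as is usual for resorcinol ethers.

Step 3
Reactants: 3 2-bromo-4-chloro-5-methoxy-3-methylphenol
Product: 4 3-bromo-5-chloro-2-hydroxy-6-methoxy-4-methylbenzaldehyde
Conditions: MgCl2 (2 equiv), Et3N (4 equiv), (CH2O)n (6 equiv), MeCN, reflux; then 1 M HCl
Reagents that add atoms: paraformaldehyde (as formaldehyde) C=O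
Why: Casnati–Skattebøl ortho-formylation; the magnesium phenoxide delivers formaldehyde to the ortho carbon and a second formaldehyde takes up hydride from the benzylic alkoxide. Only one ring position is free, so there is no positional choice, and 2-halophenols are standard substrates.

Step 4
Reactants: 4 3-bromo-5-chloro-2-hydroxy-6-methoxy-4-methylbenzaldehyde; 5 3,3-diethoxyprop-1-yne
Product: 6 rac-1-(3-bromo-5-chloro-2-hydroxy-6-methoxy-4-methylphenyl)-4,4-diethoxybut-2-yn-1-ol
Conditions: 5 (2.3 equiv), n-BuLi (2.2 equiv), THF, −78 °C; then 4, −78 °C to 0 °C; aq NH4Cl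
Reagents that add atoms: none
Why: 1,2-Addition of a lithium acetylide to a salicylaldehyde; one equivalent deprotonates the phenol and the second adds. All n-BuLi is consumed by the excess alkyne before 4 enters, so C–Br is not exchanged; the new carbinol centre is racemic and is removed in step 5.

Step 5
Reactants: 6 rac-1-(3-bromo-5-chloro-2-hydroxy-6-methoxy-4-methylphenyl)-4,4-diethoxybut-2-yn-1-ol
Product: 7 1-(3-bromo-5-chloro-2-hydroxy-6-methoxy-4-methylphenyl)-4,4-diethoxybut-2-yn-1-one
Conditions: MnO2 (15 equiv), CH2Cl2, rt
Reagents that add atoms: none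
Why: MnO2 oxidation of a benzylic and propargylic alcohol under neutral heterogeneous conditions that leave the phenol and the acetal alone; o-hydroxyaryl ynones made this way can be isolated because the phenol is held by a hydrogen bond to the ketone.

Step 6
Reactants: 7 1-(3-bromo-5-chloro-2-hydroxy-6-methoxy-4-methylphenyl)-4,4-diethoxybut-2-yn-1-one
Product: 8 1-[3-bromo-2-(tert-butyldimethylsilyloxy)-5-chloro-6-methoxy-4-methylphenyl]-4,4-diethoxybut-2-yn-1-one
Conditions: TBSOTf (1.3 equiv), 2,6-lutidine (2 equiv), CH2Cl2, −78 °C to 0 °C
Reagents that add atoms: tert-butyldimethylsilyl triflate CC(C)(C)[Si](C)(C)OS(=O)(=O)C(F)(F)F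
Why: O-Silylation of a hindered phenol with a silyl triflate and a non-nucleophilic base, fast enough at low temperature to outrun oxa-Michael closure onto the ynone. The acetal sits on an electron-poor alkyne and ionises too slowly to be attacked by the triflate.

Step 7
Reactants: 8 1-[3-bromo-2-(tert-butyldimethylsilyloxy)-5-chloro-6-methoxy-4-methylphenyl]-4,4-diethoxybut-2-yn-1-one
Product: 9 (Z)-3-bromo-1-[3-bromo-2-(tert-butyldimethylsilyloxy)-5-chloro-6-methoxy-4-methylphenyl]-4,4-diethoxybut-2-en-1-one
Conditions: LiBr (1.5 equiv), AcOH (3 equiv), MeCN, rt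
Reagents that add atoms: lithium bromide [Li+].[Br-]
Why: Hydrohalogenation of an ynone by conjugate addition of bromide and anti protonation, which gives the Z-β-bromoenone. The ketone is the only acceptor while the aldehyde is masked, so bromine ends on the acetal-bearing carbon; the alkene geometry has no bearing on the final arene.

Step 8
Reactants: 9 (Z)-3-bromo-1-[3-bromo-2-(tert-butyldimethylsilyloxy)-5-chloro-6-methoxy-4-methylphenyl]-4,4-diethoxybut-2-en-1-one
Product: 10 (Z)-2-bromo-4-[3-bromo-2-(tert-butyldimethylsilyloxy)-5-chloro-6-methoxy-4-methylphenyl]-4-oxobut-2-enal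
Conditions: TFA/H2O (4:1), CH2Cl2, 0 °C; used crude
Reagents that add atoms: water O
Why: Acid hydrolysis of a diethyl acetal, as for 2-bromoacrolein acetals. Aryl silyl ethers of acidic phenols are robust towards acid, and the vinyl bromide and the aryl halides are inert.

Step 9
Reactants: 11 methyl acetoacetate; 12 1-bromo-3-methylbut-2-ene (prenyl bromide)
Product: 13 methyl 7-methyl-3-oxooct-6-enoate
Conditions: NaH (1.1 equiv), THF, 0 °C; n-BuLi (1.05 equiv), 0 °C; then 12, 0 °C to rt; 1 M HCl
Reagents that add atoms: none
Why: Weiler γ-alkylation of the acetoacetate dianion; the more basic terminal carbanion displaces bromide at the primary carbon of 12 in an SN2 reaction.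

Step 10
Reactants: 13 methyl 7-methyl-3-oxooct-6-enoate
Product: 14 methyl 7-methyl-3-(trimethylsilyloxy)octa-2,6-dienoate (E/Z mixture)
Conditions: TMSCl (1.5 equiv), Et3N (1.6 equiv), toluene, rt; filtration under argon
Reagents that add atoms: chlorotrimethylsilane C[Si](C)(C)Cl
Why: O-Silylation of the enol of a β-keto ester, the standard first stage in the preparation of 1,3-bis(silyloxy)dienes; the geometry at C2=C3 is lost in the next step.

Step 11
Reactants: 14 methyl 7-methyl-3-(trimethylsilyloxy)octa-2,6-dienoate
Product: 15 (3Z)-1-methoxy-7-methyl-1,3-bis(trimethylsilyloxy)octa-1,3,6-triene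
Conditions: LDA (commercial solution, 1.2 equiv), THF, −78 °C; TMSCl (1.3 equiv), −78 °C to rt
Reagents that add atoms: chlorotrimethylsilane C[Si](C)(C)Cl
Why: Kinetic γ-deprotonation of the silyloxy enoate and O-silylation of the dienolate, the standard second stage for 4-alkyl-1,3-bis(silyloxy)dienes. The 3Z isomer, with the alkyl chain pointing outward, is the one that reaches the s-cis form, and the isolated prenyl double bond is not involved.

Step 12
Reactants: 10 (Z)-2-bromo-4-[3-bromo-2-(tert-butyldimethylsilyloxy)-5-chloro-6-methoxy-4-methylphenyl]-4-oxobut-2-enal; 15 (3Z)-1-methoxy-7-methyl-1,3-bis(trimethylsilyloxy)octa-1,3,6-triene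
Product: 18 pestalone G, via bromo cycloadduct 16 (not isolated), via tris-silyl benzophenone 17 (not isolated)
Conditions: 15 (1.6 equiv), 2,6-lutidine (1.2 equiv), toluene, −20 °C to rt; then Et3N·3HF (6 equiv), THF, 0 °C to rt
Reagents that add atoms: none
Why: Normal-electron-demand Diels–Alder reaction followed by aromatising eliminations, the reaction type by which vinylketene acetals and 1,3-bis(silyloxy)dienes are annulated onto haloquinones and other halogenated ene-dicarbonyl dienophiles that serve as alkyne equivalents. Ring B is closed as a six-membered carbocycle in an intermolecular [4+2] mode: C4 of 15 (future C6, carrying the prenyl group) bonds to the CH carbon of 10 (future C1), and the ketene-acetal carbon C1 of 15 (future C3) bonds to the C–Br carbon (future C2). The step needs one orientation out of two, and three features of 10 secure it: the CH carbon is the β-position of the α-bromoenal, which is the stronger and unhindered acceptor; it is the only unsubstituted alkene terminus; and a halogen on an ene-dicarbonyl double bond regularly draws the acetal carbon of such dienes to itself and sends their nucleophilic end to the other carbon. The step also needs C=C to win over the aldehyde C=O, which is why no Lewis acid is present and the solvent is non-polar. Adduct 16 carries four stereocentres as a mixture, and none needs control because all four become sp2. The anti-disposed H (α to the ketone) and Br leave as HBr to lutidine, the doubly allylic ketal then ionises and loses MeOH together with the C6–H, and 17 results. Et3N·3HF finally removes the two TMS groups and the TBS group in a weakly acidic, non-nucleophilic medium that spares the prenyl group next to C5–OH and the base- and amine-sensitive o-formyl ketone.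

## Compound list

1 | 3-methoxy-5-methylphenol | COc1cc(C)cc(O)c1 | starting material
2 | 4-chloro-3-methoxy-5-methylphenol | COc1cc(O)cc(C)c1Cl | intermediate
3 | 2-bromo-4-chloro-5-methoxy-3-methylphenol | COc1cc(O)c(Br)c(C)c1Cl | intermediate
4 | 3-bromo-5-chloro-2-hydroxy-6-methoxy-4-methylbenzaldehyde | COc1c(Cl)c(C)c(Br)c(O)c1C=O | intermediate
5 | 3,3-diethoxyprop-1-yne | C#CC(OCC)OCC | starting material
6 | rac-1-(3-bromo-5-chloro-2-hydroxy-6-methoxy-4-methylphenyl)-4,4-diethoxybut-2-yn-1-ol (racemate) | CCOC(OCC)C#CC(O)c1c(O)c(Br)c(C)c(Cl)c1OC | intermediate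
7 | 1-(3-bromo-5-chloro-2-hydroxy-6-methoxy-4-methylphenyl)-4,4-diethoxybut-2-yn-1-one | CCOC(OCC)C#CC(=O)c1c(O)c(Br)c(C)c(Cl)c1OC | intermediate
8 | 1-[3-bromo-2-(tert-butyldimethylsilyloxy)-5-chloro-6-methoxy-4-methylphenyl]-4,4-diethoxybut-2-yn-1-one | CCOC(OCC)C#CC(=O)c1c(O[Si](C)(C)C(C)(C)C)c(Br)c(C)c(Cl)c1OC | intermediate
9 | (Z)-3-bromo-1-[3-bromo-2-(tert-butyldimethylsilyloxy)-5-chloro-6-methoxy-4-methylphenyl]-4,4-diethoxybut-2-en-1-one | CCOC(OCC)/C(Br)=C/C(=O)c1c(O[Si](C)(C)C(C)(C)C)c(Br)c(C)c(Cl)c1OC | intermediate
10 | (Z)-2-bromo-4-[3-bromo-2-(tert-butyldimethylsilyloxy)-5-chloro-6-methoxy-4-methylphenyl]-4-oxobut-2-enal | O=C/C(Br)=C/C(=O)c1c(O[Si](C)(C)C(C)(C)C)c(Br)c(C)c(Cl)c1OC | intermediate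
11 | methyl acetoacetate | COC(=O)CC(C)=O | starting material
12 | 1-bromo-3-methylbut-2-ene | CC(C)=CCBr | starting material
13 | methyl 7-methyl-3-oxooct-6-enoate | COC(=O)CC(=O)CCC=C(C)C | intermediate
14 | methyl 7-methyl-3-(trimethylsilyloxy)octa-2,6-dienoate (E/Z mixture at C2=C3) | COC(=O)C=C(CCC=C(C)C)O[Si](C)(C)C | intermediate
15 | (3Z)-1-methoxy-7-methyl-1,3-bis(trimethylsilyloxy)octa-1,3,6-triene (C1=C2 geometry undefined) | COC(O[Si](C)(C)C)=C/C(O[Si](C)(C)C)=C/CC=C(C)C | intermediate
16 | 1-bromo-2-[3-bromo-2-(tert-butyldimethylsilyloxy)-5-chloro-6-methoxy-4-methylbenzoyl]-6-methoxy-3-(3-methylbut-2-enyl)-4,6-bis(trimethylsilyloxy)cyclohex-4-ene-1-carbaldehyde (mixture of diastereomers, all stereocentres erased) | O=CC1(Br)C(C(=O)c2c(O[Si](C)(C)C(C)(C)C)c(Br)c(C)c(Cl)c2OC)C(CC=C(C)C)C(O[Si](C)(C)C)=CC1(OC)O[Si](C)(C)C | intermediate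
17 | 2-[3-bromo-2-(tert-butyldimethylsilyloxy)-5-chloro-6-methoxy-4-methylbenzoyl]-3-(3-methylbut-2-enyl)-4,6-bis(trimethylsilyloxy)benzaldehyde | O=Cc1c(O[Si](C)(C)C)cc(O[Si](C)(C)C)c(CC=C(C)C)c1C(=O)c1c(OC)c(Cl)c(C)c(Br)c1O[Si](C)(C)C(C)(C)C | intermediate
18 | pestalone G, 2-(3-bromo-5-chloro-2-hydroxy-6-methoxy-4-methylbenzoyl)-4,6-dihydroxy-3-(3-methylbut-2-enyl)benzaldehyde | COc1c(Cl)c(C)c(Br)c(O)c1C(=O)c1c(C=O)c(O)cc(O)c1CC=C(C)C | target

## Step count and least certain steps

Total step count: 12. Longest linear sequence: 9 (steps 1–8 and 12). Steps 9–11 form the side branch.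

**Step 12 (key step).**
- What may go wrong: after the first C–C bond has formed, silyl transfer to the bromo-enolate may outrun ring closure at the crowded C–Br carbon. The sequence would then stop at an open-chain Mukaiyama–Michael stage.
- Second risk: the diene may add to the formyl C=O of the very electrophilic aldehyde.
- Fallback: it gives up halogen control in exchange for uncrowded sp carbons. It sets out from 8, which is hydrolysed directly (TFA/H2O or neat formic acid) to 4-[3-bromo-2-(tert-butyldimethylsilyloxy)-5-chloro-6-methoxy-4-methylphenyl]-4-oxobut-2-ynal F1.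
- With 15 in toluene, F1 should give the cyclohexa-1,4-diene adduct 2-aroyl-6-methoxy-3-(3-methylbut-2-enyl)-4,6-bis(trimethylsilyloxy)cyclohexa-1,4-diene-1-carbaldehyde F2. Loss of methanol from F2 brings the route back at 17.
- In this variant the orientation rests only on the aldehyde being the better acceptor, so positional isomers may have to be separated.

**Step 1.**
- What may go wrong: poor positional selectivity, with attack para to OMe competing with attack para to OH. Both sites are doubly activated, and the wanted one is the more crowded.
- Fallback: it lets the methoxy group alone direct the first halogenation. It sets out from 1, which is acylated (PivCl, Et3N) to 3-methoxy-5-methylphenyl pivalate F3.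
- F3 is brominated para to OMe (NBS, MeCN) to 2-bromo-5-methoxy-3-methylphenyl pivalate F4, and F4 is deacylated (K2CO3, MeOH) to 2-bromo-5-methoxy-3-methylphenol F5.
- In F5 only the position para to OH and the unreactive position between the two oxygens are open. Chlorination with NCS brings the route back at 3.

**Step 6.**
- What may go wrong: base-induced 6-endo oxa-Michael closure of the phenol onto the ynone competes with silylation of a hydrogen-bonded, hindered OH.
- Fallback: it avoids a free o-hydroxy ynone altogether. It sets out from 4, which is silylated first (TBSOTf, 2,6-lutidine) to 3-bromo-2-(tert-butyldimethylsilyloxy)-5-chloro-6-methoxy-4-methylbenzaldehyde F6.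
- The chloromagnesium acetylide of 5 is added at −78 °C and quenched cold with acetic acid to suppress O→O silyl migration. This gives 1-[3-bromo-2-(tert-butyldimethylsilyloxy)-5-chloro-6-methoxy-4-methylphenyl]-4,4-diethoxybut-2-yn-1-ol F7.
- MnO2 oxidation of F7 brings the route back at 8.

**Step 3.**
- What may go wrong: slow or incomplete formylation, because the only free carbon lies between OH and OMe on a ring deactivated by two halogens. Further condensation of the hydroxymethyl stage with unreacted phenol is also possible.
- Fallback: it replaces electrophilic substitution by halogen–metal exchange. It sets out from 3, which is iodinated at the last free position (NIS) to 2-bromo-4-chloro-6-iodo-5-methoxy-3-methylphenol F8.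
- i-PrMgCl·LiCl (2.2 equiv: first the phenoxide, then selective I/Mg exchange in the presence of C–Br) followed by DMF brings the route back at 4.

## Further compounds

F1 | step 12 | 4-[3-bromo-2-(tert-butyldimethylsilyloxy)-5-chloro-6-methoxy-4-methylphenyl]-4-oxobut-2-ynal | O=CC#CC(=O)c1c(O[Si](C)(C)C(C)(C)C)c(Br)c(C)c(Cl)c1OC
F2 | step 12 | 2-[3-bromo-2-(tert-butyldimethylsilyloxy)-5-chloro-6-methoxy-4-methylbenzoyl]-6-methoxy-3-(3-methylbut-2-enyl)-4,6-bis(trimethylsilyloxy)cyclohexa-1,4-diene-1-carbaldehyde | O=CC1=C(C(=O)c2c(O[Si](C)(C)C(C)(C)C)c(Br)c(C)c(Cl)c2OC)C(CC=C(C)C)C(O[Si](C)(C)C)=CC1(OC)O[Si](C)(C)C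
F3 | step 1 | 3-methoxy-5-methylphenyl pivalate | COc1cc(C)cc(OC(=O)C(C)(C)C)c1
F4 | step 1 | 2-bromo-5-methoxy-3-methylphenyl pivalate | COc1cc(C)c(Br)c(OC(=O)C(C)(C)C)c1
F5 | step 1 | 2-bromo-5-methoxy-3-methylphenol | COc1cc(C)c(Br)c(O)c1
F6 | step 6 | 3-bromo-2-(tert-butyldimethylsilyloxy)-5-chloro-6-methoxy-4-methylbenzaldehyde | O=Cc1c(O[Si](C)(C)C(C)(C)C)c(Br)c(C)c(Cl)c1OC
F7 | step 6 | rac-1-[3-bromo-2-(tert-butyldimethylsilyloxy)-5-chloro-6-methoxy-4-methylphenyl]-4,4-diethoxybut-2-yn-1-ol | CCOC(OCC)C#CC(O)c1c(O[Si](C)(C)C(C)(C)C)c(Br)c(C)c(Cl)c1OC
F8 | step 3 | 2-bromo-4-chloro-6-iodo-5-methoxy-3-methylphenol | Oc1c(I)c(OC)c(Cl)c(C)c1Br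
A1 | alternative 1 | 3-bromo-2-(dimethoxymethyl)-1,5-bis(methoxymethoxy)-4-(3-methylbut-2-enyl)benzene | COC(OC)c1c(Br)c(CC=C(C)C)c(OCOC)cc1OCOC
A2 | alternative 1 | 3-bromo-5-chloro-6-methoxy-2-(methoxymethoxy)-4-methylbenzaldehyde | COCOc1c(Br)c(C)c(Cl)c(OC)c1C=O
A3 | alternative 1 | rac-[3-bromo-5-chloro-6-methoxy-2-(methoxymethoxy)-4-methylphenyl][2-(dimethoxymethyl)-3,5-bis(methoxymethoxy)-6-(3-methylbut-2-enyl)phenyl]methanol | COC(OC)c1c(C(O)c2c(OC)c(Cl)c(C)c(Br)c2OCOC)c(CC=C(C)C)c(OCOC)cc1OCOC
A4 | alternative 2 | 2-bromo-4-chloro-6-iodo-5-methoxy-3-methylphenyl 2-(dimethoxymethyl)-3,5-bis(methoxymethoxy)-6-(3-methylbut-2-enyl)benzoate | COC(OC)c1c(C(=O)Oc2c(I)c(OC)c(Cl)c(C)c2Br)c(CC=C(C)C)c(OCOC)cc1OCOC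
A5 | alternative 2 | 2-(dimethoxymethyl)-3,5-bis(methoxymethoxy)-6-(3-methylbut-2-enyl)benzoic acid | COC(OC)c1c(C(=O)O)c(CC=C(C)C)c(OCOC)cc1OCOC
A6 | alternative 3 | (2-bromo-4-chloro-6-iodo-5-methoxy-3-methylphenoxy)(tert-butyl)dimethylsilane | CC(C)(C)[Si](C)(C)Oc1c(I)c(OC)c(Cl)c(C)c1Br
A7 | alternative 3 | 2-[2-(dimethoxymethyl)-3,5-bis(methoxymethoxy)-6-(3-methylbut-2-enyl)phenyl]-4,4,5,5-tetramethyl-1,3,2-dioxaborolane | COC(OC)c1c(B2OC(C)(C)C(C)(C)O2)c(CC=C(C)C)c(OCOC)cc1OCOC
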